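**Compound numbers used throughout:** 1–23 as defined in the steps and the compound list; 23 is the target.

## The problem

The target is a flavone without stereocentres, so the difficulty is purely constitutional. Ring A is a hexasubstituted benzene: C4a carries the pyranone carbonyl carbon, C8a the ring oxygen, and C5 to C8 carry four contiguous oxygens. Three of these are methyl ethers; only the C6 oxygen is a free phenol, wedged between the C5 and C7 methoxyls. Building such a ring by substitution on a simpler phenol leaves the position of the last oxygen and of the free hydroxyl to directing effects. Correcting this by selective methylation or demethylation is unreliable, and once a 5-hydroxyl is free, acid can isomerize 5,7,8- into 5,6,7-oxygenated flavones (Wessely–Moser rearrangement). Ring B has 2'-OH and 6'-OMe on both sides of C1', so the C2–C1' bond and any carbonyl attached to C1' are doubly ortho-hindered. The fragile points are the C5 methoxyl, which is peri to the C4 carbonyl and is cleaved by Lewis and strong protic acids, and the electron-rich ring A, which at the para-dihydroxy stage is oxidized by air to a quinone. The enabling feature is the oxygen pattern of ring A: the vicinal methoxyls on C7 and C8 are flanked by a para oxygen pair on C6 and C8a, and these are exactly the two ring A oxygens that are not methyl ethers. These four carbons map onto dimethyl squarate, while C4a and C5 can come from an alkenyl unit carrying the C5 methoxyl and a masked C4 acetyl group.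

## Retrosynthesis

**Final unmasking.** Target 23 is traced to its bis(benzyl ether) 22 by cutting the two O–benzyl bonds at C6 and C2'. Benzyl is preferred to methyl or methoxymethyl because it falls in one neutral hydrogenolysis; any Lewis acid strong enough to cleave an aryl methyl ether would first strip the peri C5 methoxyl. The forward step must not saturate C2=C3.

**Ring C.** Flavone 22 is opened at O1–C2 to the 1,3-diketone 20, and 20 is cut at C2–C3 to the aryl ester 19 (Baker–Venkataraman transform). Ester 19 divides at the ester C–O bond into acetophenone 14 and acid 17, activated as chloride 18. A chalcone route was weighed against this: it needs a doubly ortho-substituted aldehyde and an oxidative cyclization in the presence of two electron-rich rings. The intramolecular acyl shift is the neighbour least sensitive to the crowding at C1'. The forward reactions must acylate a hydrogen-bonded, flanked phenol.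

**Ring B.** Acid 17 comes from 2-hydroxy-6-methoxybenzoic acid 15 through benzyl ester/benzyl ether 16; the only bonds cut are O–benzyl bonds.

**Differentiating the ring A oxygens.** Acetophenone 14 is cut at its O–benzyl bond to hydroquinone ketone 13, and 13 is the hydrolysis product of ketal 12. In 13 the C8a hydroxyl is hydrogen-bonded to the acetyl carbonyl and the C6 hydroxyl is not, so the forward benzylation needs no further control element.

**Key disconnection.** Hydroquinone 12 is cut at C5–C6 (retro-electrocyclization to dienylketene 10) and the ketene is closed back onto the carbinol carbon to give cyclobutenone 9. This replaces a fully substituted arene by a four-membered ring plus a two-carbon alkenyl unit, and no positional selectivity is asked of any aromatic substitution. Every substituent of ring A is placed by connectivity. The forward reaction must turn the alkenyl group inward on ring opening and must be run without oxygen.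

**Attaching the alkenyl unit.** Cyclobutenone 9 is cut at the future C4a–C8a bond into dimethyl squarate 7 and alkenyllithium 8, generated from bromoalkene 6. The two carbonyls of 7 are equivalent, so only 1,2-addition and a single addition are required.

**The bromoalkene.** Bromide 6 is traced to enol ether 4 (C–Br cut; bromination–dehydrobromination), 4 to aldehyde 3 (C=C cut; Wittig methoxymethylenation), and 3 through ester 2 to ethyl pyruvate 1. Installing the ketal after the enol ether was rejected. A β-methoxy enone is a vinylogous ester, and acid with a diol exchanges at the β-carbon instead of ketalizing the carbonyl. The ketal is therefore installed first, on 1, where the ketone is the most electrophilic site, and bromine is introduced last under basic conditions.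

## Roads not taken

**Alternative 1:** carbonylative α-arylation with CO as C2.
- **Cut:** C1'–C2 and C2–C3 together.
- **Forward step:** zerovalent palladium from Pd(dba)2 and a bisphosphine would insert into the C–I bond of 1-(benzyloxy)-2-iodo-3-methoxybenzene A2 and take up CO. The aroylpalladium intermediate would acylate the enolate of 1-[5-(benzyloxy)-3,4,6-trimethoxy-2-(methoxymethoxy)phenyl]ethanone A3 (this is 14 with its chelated hydroxyl capped) to give diketone A1. Acid would then unmask and cyclize A1.
- **Merits:** one catalytic three-component step replaces the preparation of the ring B acid, the ester formation and the acyl shift; no acid chloride is needed.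
- **Weak points:** A2 is doubly ortho-substituted and the enolate of A3 is flanked on both sides, so CO insertion and C-acylation must outrun direct α-arylation and O-acylation. An extra protecting group is needed on the C8a oxygen. The route does not address ring A, and A3 would still have to be made.
- **Comparison:** on step count for ring C this road is shorter, and it is compatible with the chosen ring A construction. The chosen plan sets against it an intramolecular acyl transfer that is indifferent to the crowding, with no gas handling and no catalyst to tune.

**Alternative 2:** ester-tethered direct arylation.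
- **Cut:** C2–C1' only.
- **Forward step:** in 2-bromo-3-methoxyphenyl 6-(benzyloxy)-5,7,8-trimethoxy-4-oxo-4H-chromene-3-carboxylate A5, zerovalent palladium from Pd(OAc)2 and PCy3 with K2CO3 would insert into the C1'–Br bond. It would then arylate the chromone C2–H and close the six-membered lactone of A4.
- **Merits:** the most hindered bond of the molecule is made intramolecularly, and the tether later becomes the 2'-hydroxyl without a protecting group.
- **Weak points:** the chromone-3-carboxylate must first be built from the same ring A acetophenone (formylative chromone closure, oxidation, esterification). After the key step the lactone must be saponified and C3 decarboxylated. Hydroxide also attacks chromones at C2 and can open the pyranone.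
- **Comparison:** this road is better at forming the C2–C1' bond. The chosen plan is several steps shorter in the end game and never exposes the pyranone to hydroxide.

**Alternative 3:** squarate annulation of ring A onto a preformed 2-aryl-4-pyranone.
- **Cut:** C8–C8a in the key step, C4a–C5 in the preceding addition.
- **Forward step:** thermolysis of 2,3-bis(benzyloxy)-4-hydroxy-4-{6-[2-methoxy-6-(triisopropylsilyloxy)phenyl]-4-oxo-4H-pyran-3-yl}cyclobut-2-en-1-one A7 would open it to a ketene. A 6-electron electrocyclization onto the pyranone carbon that becomes C8a would give 5,8-dihydroxyflavone A6.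
- **Merits:** it is the most convergent plan. Rings B and C are in place before ring A is made, by the same pericyclic logic as the chosen route.
- **Weak points:** the oxygens map badly. The squarate alkoxy groups land on C6 and C7 and the hydroxyls on C5 and C8, whereas the target needs OH on C6 and OMe on C7. After the annulation one must methylate C5–OH (chelated) and C8–OH, remove both benzyl groups, and then methylate C7–OH selectively beside C6–OH. The pyranone must also be metalated at C3 next to its own carbonyl, and the ring closure has to engage a vinylogous-ester double bond.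
- **Comparison:** this road is better in convergence and in the number of carbon–carbon bond-forming steps. The chosen plan sets against it a one-to-one oxygen mapping (squarate methoxyls at C7 and C8, carbonyl oxygens at C6 and O1), so no late regioselective methylation is needed, and a simple alkenyllithium in place of a metalated pyranone.

Key step: step 6

Assumption: bromoalkene 6 (and hence 8 and 9) is drawn as the isomer with bromine cis to methoxyl, which should predominate; the alkene geometry disappears when C5 becomes aromatic, so the other isomer would converge on the same arene 12.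

## Route

Step 1
Reactants: 1 ethyl pyruvate
Product: 2 ethyl 2-methyl-1,3-dioxolane-2-carboxylate
Conditions: HOCH2CH2OH, p-TsOH·H2O (cat.), toluene, reflux, Dean–Stark
Reagents that add atoms: ethylene glycol, OCCO
Why: Acid-catalysed ketalization of the activated α-keto ester carbonyl, driven by azeotropic removal of water; no stereocentre is formed.

Step 2
Reactants: 2 ethyl 2-methyl-1,3-dioxolane-2-carboxylate
Product: 3 2-methyl-1,3-dioxolane-2-carbaldehyde
Conditions: i-Bu2AlH (1.05 equiv), CH2Cl2, −78 °C; MeOH, then aq. potassium sodium tartrate
Reagents that add atoms: none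
Why: Partial reduction of an α,α-dialkoxy ester; the tetrahedral aluminium hemiacetal is held at −78 °C by chelation to a dioxolane oxygen and releases the aldehyde only on work-up, and 3 has no α-hydrogen to epimerize or enolize.

Step 3
Reactants: 3 2-methyl-1,3-dioxolane-2-carbaldehyde
Product: 4 2-(2-methoxyethenyl)-2-methyl-1,3-dioxolane (mixture of E and Z isomers)
Conditions: Ph3P(CH2OMe)Cl, KOtBu, THF, 0 °C → rt
Reagents that add atoms: (methoxymethyl)triphenylphosphonium chloride, COC[P+](c1ccccc1)(c1ccccc1)c1ccccc1.[Cl-]
Why: Wittig methoxymethylenation of a non-enolizable aldehyde under basic conditions that leave the ketal untouched; the isomer mixture is acceptable because the next step passes through sp3 carbons.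

Step 4
Reactants: 4 2-(2-methoxyethenyl)-2-methyl-1,3-dioxolane
Product: 6 2-[(Z)-1-bromo-2-methoxyethenyl]-2-methyl-1,3-dioxolane, via dibromide 5 (not isolated)
Conditions: Br2 (1.0 equiv), CH2Cl2, −78 °C; then DBU (1.5 equiv), −78 °C → rt
Reagents that add atoms: bromine, BrBr
Why: Bromine adds to the electron-rich enol ether and the amidine base removes HBr with the anomeric bromide as leaving group, the standard bromination–dehydrobromination route to β-bromo enol ethers; the isomer with the bulky ketal trans to methoxyl is expected, and the basic quench protects the dioxolane.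

Step 5
Reactants: 6 2-[(Z)-1-bromo-2-methoxyethenyl]-2-methyl-1,3-dioxolane; 7 dimethyl squarate
Product: 9 4-hydroxy-2,3-dimethoxy-4-[(E)-2-methoxy-1-(2-methyl-1,3-dioxolan-2-yl)ethenyl]cyclobut-2-en-1-one (racemic), via alkenyllithium 8 (not isolated)
Conditions: t-BuLi (2.0 equiv), THF, −78 °C; cannulate into 7, THF, −78 °C; aq. NH4Cl, −78 °C
Reagents that add atoms: none
Why: Bromine–lithium exchange with retention gives an alkenyllithium held by the cis methoxyl and a ketal oxygen (the behaviour of α-lithio enone ketals), which adds 1,2 to one of the two equivalent squarate carbonyls; inverse addition at −78 °C limits double addition, and the racemic carbinol centre is erased in step 6.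

Step 6
Reactants: 9 4-hydroxy-2,3-dimethoxy-4-[(E)-2-methoxy-1-(2-methyl-1,3-dioxolan-2-yl)ethenyl]cyclobut-2-en-1-one
Product: 12 2,3,5-trimethoxy-6-(2-methyl-1,3-dioxolan-2-yl)benzene-1,4-diol, via dienylketene 10 (not isolated), via cyclohexadienone 11 (not isolated)
Conditions: toluene (degassed), 110 °C, Ar
Reagents that add atoms: none
Why: Heating opens the cyclobutenone by a thermally allowed conrotatory 4-electron electrocyclic cleavage of the bond between the carbinol carbon and the ring carbonyl, giving dienylketene 10. The ketene carbon (future C6) then bonds to the methoxy-bearing alkene terminus (future C5) in a disrotatory 6-electron electrocyclization that closes the six-membered carbocycle, ring A, as cyclohexadienone 11. Transfer of the C5 hydrogen to oxygen (keto–enol tautomerization) aromatizes 11 to hydroquinone 12. The closest known reaction type is the thermal ring expansion of 4-alkenyl- and 4-aryl-4-hydroxycyclobutenones derived from squarate esters to hydroquinones (Moore rearrangement). The only stereocentres involved, the racemic carbinol of 9 and the transient sp3 carbon of 11, vanish on aromatization, so no stereocontrol is needed. The selectivity that matters is torquoselectivity: the electron-donating hydroxyl prefers to rotate outward, which turns the alkenyl group inward beside the ketene. Regiochemistry is fixed by connectivity, since the alkenyl group offers a single terminus and the squarate carbons keep their order, so the carbonyl-derived oxygens end at C6 and C8a and the methoxyls at C5, C7 and C8. Exclusion of oxygen keeps 12 from going on to the quinone.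

Step 7
Reactants: 12 2,3,5-trimethoxy-6-(2-methyl-1,3-dioxolan-2-yl)benzene-1,4-diol
Product: 13 1-(2,5-dihydroxy-3,4,6-trimethoxyphenyl)ethan-1-one
Conditions: 1 M HCl (aq.), THF, rt, Ar
Reagents that add atoms: water, O
Why: Acid-catalysed ketal hydrolysis; dilute acid leaves the aryl methyl ethers alone, and the product is stabilized by the hydrogen bond between the C8a hydroxyl and the new carbonyl.

Step 8
Reactants: 13 1-(2,5-dihydroxy-3,4,6-trimethoxyphenyl)ethan-1-one
Product: 14 1-[5-(benzyloxy)-2-hydroxy-3,4,6-trimethoxyphenyl]ethan-1-one
Conditions: BnBr (1.05 equiv), K2CO3, acetone, reflux, Ar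
Reagents that add atoms: benzyl bromide, BrCc1ccccc1
Why: Williamson etherification under chelation control; the hydroxyl ortho to the acetyl group is locked in a hydrogen bond and stays unreactive toward carbonate and benzyl bromide, so the other hydroxyl (future C6–OH) is alkylated.

Step 9
Reactants: 15 2-hydroxy-6-methoxybenzoic acid
Product: 16 benzyl 2-(benzyloxy)-6-methoxybenzoate
Conditions: BnBr (2.3 equiv), K2CO3, DMF, 60 °C
Reagents that add atoms: benzyl bromide, BrCc1ccccc1
Why: Exhaustive O-alkylation of carboxylate and phenoxide (Williamson type); the ester is a temporary by-product of protecting the phenol.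

Step 10
Reactants: 16 benzyl 2-(benzyloxy)-6-methoxybenzoate
Product: 17 2-(benzyloxy)-6-methoxybenzoic acid
Conditions: KOH, EtOH–H2O, reflux; then aq. HCl
Reagents that add atoms: potassium hydroxide, [K+].[OH-]
Why: Saponification of the hindered benzyl ester, which needs heat because of the two ortho substituents; the benzyl aryl ether is inert to base.

Step 11
Reactants: 17 2-(benzyloxy)-6-methoxybenzoic acid; 14 1-[5-(benzyloxy)-2-hydroxy-3,4,6-trimethoxyphenyl]ethan-1-one
Product: 19 2-acetyl-4-(benzyloxy)-3,5,6-trimethoxyphenyl 2-(benzyloxy)-6-methoxybenzoate, via acid chloride 18 (not isolated)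
Conditions: (COCl)2, DMF (cat.), CH2Cl2, 0 °C → rt; evaporate; 14, pyridine, DMAP (cat.), 60 °C
Reagents that add atoms: none
Why: Acid chloride formation through the chloroiminium (Vilsmeier-type) catalyst, then DMAP-catalysed acyl transfer; the acylpyridinium intermediate is reactive enough to esterify the hydrogen-bonded, flanked phenol.

Step 12
Reactants: 19 2-acetyl-4-(benzyloxy)-3,5,6-trimethoxyphenyl 2-(benzyloxy)-6-methoxybenzoate
Product: 20 1-[5-(benzyloxy)-2-hydroxy-3,4,6-trimethoxyphenyl]-3-[2-(benzyloxy)-6-methoxyphenyl]propane-1,3-dione
Conditions: KOtBu (3 equiv), THF, 0 °C → rt; then aq. HCl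
Reagents that add atoms: none
Why: Baker–Venkataraman rearrangement; the methyl ketone enolate attacks the neighbouring ester carbonyl through a six-membered cyclic alkoxide and expels the phenoxide, forming the C2–C3 bond intramolecularly despite the hindered acyl group.

Step 13
Reactants: 20 1-[5-(benzyloxy)-2-hydroxy-3,4,6-trimethoxyphenyl]-3-[2-(benzyloxy)-6-methoxyphenyl]propane-1,3-dione
Product: 22 6-(benzyloxy)-2-[2-(benzyloxy)-6-methoxyphenyl]-5,7,8-trimethoxy-4H-chromen-4-one, via hemiketal 21 (not isolated)
Conditions: AcOH, H2SO4 (cat.), 60 °C
Reagents that add atoms: none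
Why: Acid-catalysed cyclodehydration of the 2-hydroxyaryl 1,3-diketone; only the C8a hydroxyl is free, so the hemiketal forms on the ring B carbonyl and loses water to a single flavone, and the mild acid spares the benzyl ethers and the C5 methoxyl.

Step 14
Reactants: 22 6-(benzyloxy)-2-[2-(benzyloxy)-6-methoxyphenyl]-5,7,8-trimethoxy-4H-chromen-4-one
Product: 23 6-hydroxy-2-(2-hydroxy-6-methoxyphenyl)-5,7,8-trimethoxy-4H-chromen-4-one (6,2'-dihydroxy-5,7,8,6'-tetramethoxyflavone)
Conditions: H2 (1 atm), Pd/C (10%), EtOAc–MeOH, rt
Reagents that add atoms: none
Why: Catalytic hydrogenolysis of both benzyl aryl ethers under neutral conditions; the methyl ethers and the pyranone double bond are not expected to be touched at ambient pressure.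

## Compound list

1 | ethyl pyruvate (ethyl 2-oxopropanoate) | CCOC(=O)C(C)=O | starting material
2 | ethyl 2-methyl-1,3-dioxolane-2-carboxylate | CCOC(=O)C1(C)OCCO1 | intermediate
3 | 2-methyl-1,3-dioxolane-2-carbaldehyde | CC1(C=O)OCCO1 | intermediate
4 | 2-(2-methoxyethenyl)-2-methyl-1,3-dioxolane (mixture of E and Z isomers) | COC=CC1(C)OCCO1 | intermediate
5 | 2-(1,2-dibromo-2-methoxyethyl)-2-methyl-1,3-dioxolane (mixture of diastereomers) | COC(Br)C(Br)C1(C)OCCO1 | intermediate (not isolated)
6 | 2-[(Z)-1-bromo-2-methoxyethenyl]-2-methyl-1,3-dioxolane | CO/C=C(\Br)C1(C)OCCO1 | intermediate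
7 | dimethyl squarate (3,4-dimethoxycyclobut-3-ene-1,2-dione) | COC1=C(OC)C(=O)C1=O | starting material
8 | [(E)-2-methoxy-1-(2-methyl-1,3-dioxolan-2-yl)ethenyl]lithium (lithium cis to methoxyl) | CO/C=C(\[Li])C1(C)OCCO1 | intermediate (not isolated)
9 | 4-hydroxy-2,3-dimethoxy-4-[(E)-2-methoxy-1-(2-methyl-1,3-dioxolan-2-yl)ethenyl]cyclobut-2-en-1-one (racemic) | CO/C=C(\C1(O)C(OC)=C(OC)C1=O)C1(C)OCCO1 | intermediate
10 | (3Z,5E)-4-hydroxy-2,3,6-trimethoxy-5-(2-methyl-1,3-dioxolan-2-yl)hexa-1,3,5-trien-1-one (dienylketene) | O=C=C(OC)/C(OC)=C(O)\C(=C/OC)C1(C)OCCO1 | intermediate (not isolated)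
11 | 4-hydroxy-2,3,6-trimethoxy-5-(2-methyl-1,3-dioxolan-2-yl)cyclohexa-2,4-dien-1-one (racemic) | COC1C(=O)C(OC)=C(OC)C(O)=C1C1(C)OCCO1 | intermediate (not isolated)
12 | 2,3,5-trimethoxy-6-(2-methyl-1,3-dioxolan-2-yl)benzene-1,4-diol, also named 2-(2,5-dihydroxy-3,4,6-trimethoxyphenyl)-2-methyl-1,3-dioxolane | COc1c(O)c(OC)c(OC)c(O)c1C1(C)OCCO1 | intermediate
13 | 1-(2,5-dihydroxy-3,4,6-trimethoxyphenyl)ethan-1-one | CC(=O)c1c(O)c(OC)c(OC)c(O)c1OC | intermediate
14 | 1-[5-(benzyloxy)-2-hydroxy-3,4,6-trimethoxyphenyl]ethan-1-one | CC(=O)c1c(O)c(OC)c(OC)c(OCc2ccccc2)c1OC | intermediate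
15 | 2-hydroxy-6-methoxybenzoic acid | COc1cccc(O)c1C(=O)O | starting material
16 | benzyl 2-(benzyloxy)-6-methoxybenzoate | COc1cccc(OCc2ccccc2)c1C(=O)OCc1ccccc1 | intermediate
17 | 2-(benzyloxy)-6-methoxybenzoic acid | COc1cccc(OCc2ccccc2)c1C(=O)O | intermediate
18 | 2-(benzyloxy)-6-methoxybenzoyl chloride | COc1cccc(OCc2ccccc2)c1C(Cl)=O | intermediate (not isolated)
19 | 2-acetyl-4-(benzyloxy)-3,5,6-trimethoxyphenyl 2-(benzyloxy)-6-methoxybenzoate | CC(=O)c1c(OC(=O)c2c(OC)cccc2OCc2ccccc2)c(OC)c(OC)c(OCc2ccccc2)c1OC | intermediate
20 | 1-[5-(benzyloxy)-2-hydroxy-3,4,6-trimethoxyphenyl]-3-[2-(benzyloxy)-6-methoxyphenyl]propane-1,3-dione (drawn as diketone; enol tautomer expected to be present) | COc1cccc(OCc2ccccc2)c1C(=O)CC(=O)c1c(O)c(OC)c(OC)c(OCc2ccccc2)c1OC | intermediate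
21 | 6-(benzyloxy)-2-[2-(benzyloxy)-6-methoxyphenyl]-2-hydroxy-5,7,8-trimethoxy-2,3-dihydro-4H-chromen-4-one (racemic hemiketal) | COc1cccc(OCc2ccccc2)c1C1(O)CC(=O)c2c(OC)c(OCc3ccccc3)c(OC)c(OC)c2O1 | intermediate (not isolated)
22 | 6-(benzyloxy)-2-[2-(benzyloxy)-6-methoxyphenyl]-5,7,8-trimethoxy-4H-chromen-4-one | COc1cccc(OCc2ccccc2)c1-c1cc(=O)c2c(OC)c(OCc3ccccc3)c(OC)c(OC)c2o1 | intermediate
23 | 6-hydroxy-2-(2-hydroxy-6-methoxyphenyl)-5,7,8-trimethoxy-4H-chromen-4-one (6,2'-dihydroxy-5,7,8,6'-tetramethoxyflavone) | COc1cccc(O)c1-c1cc(=O)c2c(OC)c(O)c(OC)c(OC)c2o1 | target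

## Step count and risk

Total step count: 14. Longest linear sequence: 12 steps (steps 1–8 and 11–14, from ethyl pyruvate); the ring B arm (steps 9 and 10) joins at step 11.

**Step 6 (key step).** The most likely failure is ring opening with the wrong sense of rotation (alkenyl outward, hydroxyl inward), after which the ketene is trapped by its own hydroxyl as a butenolide. This is made more likely by the bulky quaternary ketal on the alkene carbon attached to the ring. Oxidation of the electron-rich hydroquinone to the quinone during isolation is the second risk. The fallback sets out from 9. The carbinol would be silylated (Me3SiCl, Et3N, CH2Cl2) to 2,3-dimethoxy-4-[(E)-2-methoxy-1-(2-methyl-1,3-dioxolan-2-yl)ethenyl]-4-(trimethylsilyloxy)cyclobut-2-en-1-one F1. A silyl ether cannot lactonize, so the unproductive ketene can only return to the cyclobutenone. Thermolysis in toluene should then give the monosilylated hydroquinone 2,3,6-trimethoxy-5-(2-methyl-1,3-dioxolan-2-yl)-4-(trimethylsilyloxy)phenol F2, which is also less prone to oxidation. Aqueous HCl in THF would remove the silyl group and the ketal together, and the route is rejoined at 13.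

**Step 5.** The most likely failure is decomposition of alkenyllithium 8 by β-elimination before it adds (loss of lithium methoxide, or opening of the ketal), or a second addition to the remaining carbonyl. The fallback sets out from 7 and brings the acetyl group in after the benzannulation. Methoxyethene would be brominated to 1,2-dibromo-1-methoxyethane F3 and dehydrobrominated with DBU to (Z)-1-bromo-2-methoxyethene F4. Exchange with t-BuLi (THF, −78 °C) would give [(Z)-2-methoxyethenyl]lithium F5, a member of the long-used class of (Z)-2-alkoxyvinyllithiums. Addition to 7 would give 4-hydroxy-2,3-dimethoxy-4-[(Z)-2-methoxyethenyl]cyclobut-2-en-1-one F6, and thermolysis would give 2,3,5-trimethoxybenzene-1,4-diol F7. Its single unsubstituted ring carbon is the future C4a, so acetylation there (AcOH, BF3·OEt2, 70 °C; Friedel–Crafts or Fries type) returns to the route at 13. The price is a Lewis acid next to the C5 methoxyl, which is why this is the fallback and not the plan.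

**Step 4.** The most likely failure is opening of the dioxolane by HBr formed before the base takes over, or substitution of the anomeric bromide by the amine in place of elimination. The fallback sets out from 4 and needs no bromide. The (Z)-isomer of 4 would be lithiated at the methoxy-bearing carbon (t-BuLi, THF, −78 → 0 °C; α-lithiation of an enol ether) to [(Z)-1-methoxy-2-(2-methyl-1,3-dioxolan-2-yl)ethenyl]lithium F8. Addition to 7 would give the isomeric 4-hydroxy-2,3-dimethoxy-4-[(Z)-1-methoxy-2-(2-methyl-1,3-dioxolan-2-yl)ethenyl]cyclobut-2-en-1-one F9. Its thermolysis closes ring A between C4a and C8a and places the methoxyl again on C5, so it should give the same hydroquinone; the route is rejoined at 12.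

**Step 11.** The most likely failure is incomplete O-acylation: phenol 14 is hydrogen-bonded and flanked on both sides and acid chloride 18 is doubly ortho-substituted, so decomposition of 18 may outrun acyl transfer. The fallback sets out from 14 and 17. It is direct C-acylation of the lithium enolate–phenoxide of 14 (LiN(SiMe3)2, at least 3 equiv, THF, −78 °C → rt) with 18. Any O-acylated material rearranges under the same conditions. The route is rejoined at 20, and no new compound is made.

## Further compounds

F1 | step 6 | 2,3-dimethoxy-4-[(E)-2-methoxy-1-(2-methyl-1,3-dioxolan-2-yl)ethenyl]-4-(trimethylsilyloxy)cyclobut-2-en-1-one | CO/C=C(\C1(O[Si](C)(C)C)C(OC)=C(OC)C1=O)C1(C)OCCO1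
F2 | step 6 | 2,3,6-trimethoxy-5-(2-methyl-1,3-dioxolan-2-yl)-4-(trimethylsilyloxy)phenol | COc1c(O)c(OC)c(OC)c(O[Si](C)(C)C)c1C1(C)OCCO1
F3 | step 5 | 1,2-dibromo-1-methoxyethane | COC(Br)CBr
F4 | step 5 | (Z)-1-bromo-2-methoxyethene | CO/C=C\Br
F5 | step 5 | [(Z)-2-methoxyethenyl]lithium | CO/C=C\[Li]
F6 | step 5 | 4-hydroxy-2,3-dimethoxy-4-[(Z)-2-methoxyethenyl]cyclobut-2-en-1-one | CO/C=C\C1(O)C(OC)=C(OC)C1=O
F7 | step 5 | 2,3,5-trimethoxybenzene-1,4-diol | COc1cc(O)c(OC)c(OC)c1O
F8 | step 4 | [(Z)-1-methoxy-2-(2-methyl-1,3-dioxolan-2-yl)ethenyl]lithium | CO/C([Li])=C\C1(C)OCCO1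
F9 | step 4 | 4-hydroxy-2,3-dimethoxy-4-[(Z)-1-methoxy-2-(2-methyl-1,3-dioxolan-2-yl)ethenyl]cyclobut-2-en-1-one | CO/C(=C\C1(C)OCCO1)C1(O)C(OC)=C(OC)C1=O
F0 | step 11 | none | none
A1 | alternative 1 | 1-[5-(benzyloxy)-3,4,6-trimethoxy-2-(methoxymethoxy)phenyl]-3-[2-(benzyloxy)-6-methoxyphenyl]propane-1,3-dione | COc1cccc(OCc2ccccc2)c1C(=O)CC(=O)c1c(OCOC)c(OC)c(OC)c(OCc2ccccc2)c1OC
A2 | alternative 1 | 1-(benzyloxy)-2-iodo-3-methoxybenzene | COc1cccc(OCc2ccccc2)c1I
A3 | alternative 1 | 1-[5-(benzyloxy)-3,4,6-trimethoxy-2-(methoxymethoxy)phenyl]ethan-1-one | CC(=O)c1c(OCOC)c(OC)c(OC)c(OCc2ccccc2)c1OC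
A4 | alternative 2 | 9-(benzyloxy)-1,8,10,11-tetramethoxychromeno[4,3-b]chromene-6,7-dione | COc1cccc2OC(=O)c3c(-c12)oc1c(OC)c(OC)c(OCc4ccccc4)c(OC)c1c3=O
A5 | alternative 2 | 2-bromo-3-methoxyphenyl 6-(benzyloxy)-5,7,8-trimethoxy-4-oxo-4H-chromene-3-carboxylate | COc1cccc(OC(=O)c2coc3c(OC)c(OC)c(OCc4ccccc4)c(OC)c3c2=O)c1Br
A6 | alternative 3 | 6,7-bis(benzyloxy)-5,8-dihydroxy-2-[2-methoxy-6-(triisopropylsilyloxy)phenyl]-4H-chromen-4-one | COc1cccc(O[Si](C(C)C)(C(C)C)C(C)C)c1-c1cc(=O)c2c(O)c(OCc3ccccc3)c(OCc3ccccc3)c(O)c2o1
A7 | alternative 3 | 2,3-bis(benzyloxy)-4-hydroxy-4-{6-[2-methoxy-6-(triisopropylsilyloxy)phenyl]-4-oxo-4H-pyran-3-yl}cyclobut-2-en-1-one | COc1cccc(O[Si](C(C)C)(C(C)C)C(C)C)c1-c1cc(=O)c(co1)C1(O)C(OCc2ccccc2)=C(OCc2ccccc2)C1=O
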